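**Plan**

- Numbering: ring C1 (C=O), C2 (C–N), C3 (=CH), C4 (tertiary C–OH), C5 (CHOH), C6 (CH2); triene C1′–C7′.
- Cuts, last bond first: the 4,5-acetonide; C2′–C3′ (Heck coupling of a C4 vinyl group with a 5-iodopentadienamide); C2–N (copper-catalysed amidation of a C2 iodide); C2=C3 (ring-closing metathesis); C1–vinyl and both C4–vinyl bonds (Grignard additions to a D-malic acid frame).
- Feature used: C4 carries two sp2 carbon arms, ring C3 and chain C1′. In the open-chain precursor it can therefore be a divinyl carbinol carbon that is not yet a stereocentre, next to the C5 carbinol; a dioxolane across O4/O5 makes the two vinyl groups diastereotopic.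
- Forward: D-malic acid → dioxolanone → divinyl diol acetonide → vinyl ketone → metathesis closes the cyclohexenone (the only ring built; the cyclopentenone comes from cyclopentane-1,3-dione) → C2 iodide → upper dienamide → lower trienamide arm → free diol.
- Stereochemistry: C5 (R) is C2 of D-malic acid. C4 (S) arises in the metathesis, because only the vinyl group cis to the C5 arm can close a cis-fused ring, which is the cis-4,5-diol. Side-chain C6 (R) comes from methylation of an (R)-4-benzyloxazolidinone imide. The alkenes are E from stabilised Wittig reagents, a Takai olefination and the Heck step.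

Key step: step 10

Remark: the target as drawn is the cis-diol (4S,5R), and the aminocyclopentenone is handled as the 2-hydroxy-5-oxocyclopent-1-enyl amide tautomer of the given structure.

**Main line: D-malic acid to the iodoenone**

Step 1
Reactants: 1 D-malic acid
Product: 2 (R)-2-(2,2-dimethyl-5-oxo-1,3-dioxolan-4-yl)acetic acid
Conditions: 2,2-dimethoxypropane, p-TsOH·H2O (cat.), rt
Reagents that add atoms: 2,2-dimethoxypropane, COC(C)(C)OC
Why: Acid-catalysed ketal exchange ties the α-hydroxy acid into the five-membered dioxolanone in preference to the six-membered alternative, so only the β-carboxyl stays free and the stereocentre is untouched.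

Step 2
Reactants: 2 (R)-2-(2,2-dimethyl-5-oxo-1,3-dioxolan-4-yl)acetic acid
Product: 3 (R)-5-(2-hydroxyethyl)-2,2-dimethyl-1,3-dioxolan-4-one
Conditions: BH3·SMe2, THF, 0 °C to rt; neutral aqueous work-up
Reagents that add atoms: none
Why: Borane reduces a carboxylic acid through its acyloxyborane much faster than it touches the lactone-type ester, and a work-up without acid keeps the hydroxy ester from relactonising.

Step 3
Reactants: 3 (R)-5-(2-hydroxyethyl)-2,2-dimethyl-1,3-dioxolan-4-one
Product: 4 (R)-5-[2-(tert-butyldiphenylsilyloxy)ethyl]-2,2-dimethyl-1,3-dioxolan-4-one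
Conditions: TBDPSCl, imidazole, CH2Cl2, 0 °C to rt
Reagents that add atoms: tert-butylchlorodiphenylsilane, CC(C)(C)[Si](Cl)(c1ccccc1)c1ccccc1
Why: Imidazole-promoted silylation of a primary alcohol is routine, and the TBDPS ether is chosen because it must outlast the Grignard reagent of step 4 and the acid catalyst of step 5.

Step 4
Reactants: 4 (R)-5-[2-(tert-butyldiphenylsilyloxy)ethyl]-2,2-dimethyl-1,3-dioxolan-4-one; 5 vinylmagnesium bromide
Product: 7 (R)-6-(tert-butyldiphenylsilyloxy)-3-vinylhex-1-ene-3,4-diol, via hydroxy vinyl ketone 6 (not isolated)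
Conditions: CH2=CHMgBr (5 equiv.), THF, −78 to 0 °C; aqueous work-up
Reagents that add atoms: none
Why: In this double Grignard addition to an ester-type carbonyl the first vinyl group opens the dioxolanone to ketone 6 with loss of acetone (which takes up part of the excess reagent), the magnesium α-alkoxide chelate steers the second vinyl group into 1,2-addition, and the new carbinol carbon carries two identical vinyl groups and so is not a stereocentre while C5 is untouched.

Step 5
Reactants: 7 (R)-6-(tert-butyldiphenylsilyloxy)-3-vinylhex-1-ene-3,4-diol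
Product: 8 tert-butyl{2-[(R)-2,2-dimethyl-5,5-divinyl-1,3-dioxolan-4-yl]ethoxy}diphenylsilane
Conditions: 2-methoxypropene, PPTS (cat.), CH2Cl2, 0 °C to rt
Reagents that add atoms: 2-methoxypropene, COC(C)=C
Why: Acid-catalysed acetonide formation from an enol ether closes the only ring available to the 1,2-diol now that the primary hydroxyl is silylated, and PPTS is too weak to ionise the divinyl carbinol.

Step 6
Reactants: 8 tert-butyl{2-[(R)-2,2-dimethyl-5,5-divinyl-1,3-dioxolan-4-yl]ethoxy}diphenylsilane
Product: 9 2-[(R)-2,2-dimethyl-5,5-divinyl-1,3-dioxolan-4-yl]ethanol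
Conditions: Bu4NF, THF, 0 °C to rt
Reagents that add atoms: none
Why: Fluoride cleaves the silyl ether through the strong Si–F bond while the acetonide and the vinyl groups are inert.

Step 7
Reactants: 9 2-[(R)-2,2-dimethyl-5,5-divinyl-1,3-dioxolan-4-yl]ethanol
Product: 10 2-[(R)-2,2-dimethyl-5,5-divinyl-1,3-dioxolan-4-yl]acetaldehyde
Conditions: Dess–Martin periodinane, CH2Cl2, 0 °C to rt
Reagents that add atoms: none
Why: Dess–Martin oxidation takes the primary alcohol to the aldehyde without base, which avoids β-elimination of the ring oxygen from the β-alkoxy aldehyde.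

Step 8
Reactants: 10 2-[(R)-2,2-dimethyl-5,5-divinyl-1,3-dioxolan-4-yl]acetaldehyde; 5 vinylmagnesium bromide
Product: 11 1-[(R)-2,2-dimethyl-5,5-divinyl-1,3-dioxolan-4-yl]but-3-en-2-ol (both carbinol epimers)
Conditions: CH2=CHMgBr, THF, −78 °C; aqueous work-up
Reagents that add atoms: none
Why: Grignard 1,2-addition to the aldehyde is fast at low temperature, and the new carbinol centre may form as an epimer mixture because it becomes the ketone in step 9.

Step 9
Reactants: 11 1-[(R)-2,2-dimethyl-5,5-divinyl-1,3-dioxolan-4-yl]but-3-en-2-ol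
Product: 12 (R)-1-(2,2-dimethyl-5,5-divinyl-1,3-dioxolan-4-yl)but-3-en-2-one
Conditions: Dess–Martin periodinane, CH2Cl2, 0 °C to rt; used at once
Reagents that add atoms: none
Why: Dess–Martin oxidation converts both epimers of the allylic alcohol into the one vinyl ketone under base-free conditions that spare the β-alkoxy ketone.

Step 10
Reactants: 12 (R)-1-(2,2-dimethyl-5,5-divinyl-1,3-dioxolan-4-yl)but-3-en-2-one
Product: 13 (3aR,7aS)-7a-ethenyl-2,2-dimethyl-3a,4-dihydro-1,3-benzodioxol-5(7aH)-one (cis-fused 4,5-O-isopropylidene-4-vinylcyclohex-2-enone)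
Conditions: second-generation Grubbs catalyst (H2IMes)(PCy3)Cl2Ru=CHPh (5 mol%), CH2Cl2 (0.005 M), 40 °C
Reagents that add atoms: none
Why: The ruthenium benzylidene exchanges onto a monosubstituted alkene of 12, the new alkylidene undergoes [2+2] cycloaddition with the partner alkene, and cycloreversion of the metallacyclobutane releases ethene and forms the C2=C3 bond. The closest known reaction types are ring-closing enone–olefin metathesis to cyclohex-2-enones and group-selective ring-closing metathesis of divinyl carbinols. The cyclohexenone closes as a six-membered carbocycle from a 1,7-diene, annulated onto the dioxolane with the new double bond inside the ring. C4 becomes a stereocentre here and is controlled by C5 through the dioxolane: only the vinyl group cis to the C5 CH2C(O) arm can reach the enone and give a cis-fused bicyclo[4.3.0] skeleton, whereas the trans vinyl group would have to span a strained trans-fused dioxolane on a flattened cyclohexenone. The step needs selection between two diastereotopic vinyl groups, which the acetonide secures (a carbene loaded on the wrong vinyl group can pass on by alkylidene exchange), and ring closure over oligomerisation, which high dilution secures. The product enone is an electron-poor cis-disubstituted alkene and the remaining vinyl group sits on a quaternary carbon, so neither should react further.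

Step 11
Reactants: 13 (3aR,7aS)-7a-ethenyl-2,2-dimethyl-3a,4-dihydro-1,3-benzodioxol-5(7aH)-one
Product: 14 (3aR,7aS)-7a-ethenyl-6-iodo-2,2-dimethyl-3a,4-dihydro-1,3-benzodioxol-5(7aH)-one (iodine on C2 of the enone)
Conditions: I2, pyridine, CH2Cl2, 0 °C to rt
Reagents that add atoms: iodine, II
Why: This enone α-iodination runs by conjugate addition of pyridine, iodination of the enolate at C2 and loss of pyridine (a Baylis–Hillman-type addition–elimination), it is known for 4,4-disubstituted cyclohexenones, and iodine does not add to the isolated vinyl group under these conditions.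

**Fragment 1: the upper dienamide**

Step 12
Reactants: 15 (R)-4-benzyloxazolidin-2-one; 16 hexanoyl chloride
Product: 17 (R)-4-benzyl-3-hexanoyloxazolidin-2-one
Conditions: Et3N, DMAP (cat.), CH2Cl2, 0 °C to rt
Reagents that add atoms: none
Why: DMAP-catalysed N-acylation of the oxazolidinone by the acid chloride gives the imide without a strong base.

Step 13
Reactants: 17 (R)-4-benzyl-3-hexanoyloxazolidin-2-one
Product: 19 (R)-4-benzyl-3-[(R)-2-methylhexanoyl]oxazolidin-2-one, via sodium Z-enolate 18 (not isolated)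
Conditions: NaN(SiMe3)2, THF, −78 °C; then MeI, −78 °C
Reagents that add atoms: iodomethane, CI
Why: In this Evans asymmetric alkylation the chelated Z-enolate 18 is methylated on the face opposite the benzyl group of the (R)-auxiliary, which sets the (R) methyl-bearing centre (C6 of the side chain), and the minor diastereomer can be removed by chromatography.

Step 14
Reactants: 19 (R)-4-benzyl-3-[(R)-2-methylhexanoyl]oxazolidin-2-one
Product: 20 (R)-2-methylhexan-1-ol
Conditions: LiBH4, MeOH (1 equiv.), Et2O, 0 °C
Reagents that add atoms: none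
Why: LiBH4 reduces the exocyclic imide carbonyl, which releases the primary alcohol without epimerising the α-centre and returns the auxiliary.

Step 15
Reactants: 20 (R)-2-methylhexan-1-ol
Product: 22 (2E,4R)-2,4-dimethyloct-2-enal, via (R)-2-methylhexanal 21 (not isolated)
Conditions: Dess–Martin periodinane, CH2Cl2, 0 °C to rt; filtration through silica; then Ph3P=C(CH3)CHO, toluene, 90 °C
Reagents that add atoms: 2-(triphenylphosphoranylidene)propanal, CC(C=O)=P(c1ccccc1)(c1ccccc1)c1ccccc1
Why: Dess–Martin oxidation gives the volatile aldehyde 21, which is used at once as a solution in a Wittig reaction with a stabilised, non-basic formyl ylide that should keep the α-centre intact and give the E trisubstituted enal.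

Step 16
Reactants: 22 (2E,4R)-2,4-dimethyloct-2-enal
Product: 23 (2E,4E,6R)-4,6-dimethyldeca-2,4-dienamide
Conditions: Ph3P=CHC(O)NH2, toluene, 90 °C
Reagents that add atoms: 2-(triphenylphosphoranylidene)acetamide, NC(=O)C=P(c1ccccc1)(c1ccccc1)c1ccccc1
Why: Wittig olefination with the stabilised carbamoyl ylide forms the E C2=C3 bond and brings in the primary amide directly.

**First coupling**

Step 17
Reactants: 14 (3aR,7aS)-7a-ethenyl-6-iodo-2,2-dimethyl-3a,4-dihydro-1,3-benzodioxol-5(7aH)-one; 23 (2E,4E,6R)-4,6-dimethyldeca-2,4-dienamide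
Product: 24 (2E,4E,6R)-N-[(3aR,7aS)-7a-ethenyl-2,2-dimethyl-5-oxo-3a,4,5,7a-tetrahydro-1,3-benzodioxol-6-yl]-4,6-dimethyldeca-2,4-dienamide
Conditions: CuI (10 mol%), N,N′-dimethylethane-1,2-diamine (20 mol%), K2CO3, toluene, 60 °C
Reagents that add atoms: none
Why: In this Goldberg-type amidation of a vinyl iodide the diamine-ligated copper amidate inserts into the activated C2–I bond of the α-iodoenone and C–N reductive elimination follows, and the weak, poorly soluble base is chosen to spare the β-alkoxy ketone while the vinyl group and acetonide look on.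

**Fragment 2: the lower iododienamide**

Step 18
Reactants: 25 ethyl (E)-4-oxobut-2-enoate
Product: 26 ethyl (2E,4E)-5-iodopenta-2,4-dienoate
Conditions: CrCl2 (6 equiv.), CHI3 (2 equiv.), THF, 0 °C, dark
Reagents that add atoms: iodoform, IC(I)I
Why: In the Takai olefination the geminal dichromium species made from CHI3 and CrCl2 adds to the aldehyde and eliminates to the E vinyl iodide, leaving the conjugated ester alone.

Step 19
Reactants: 26 ethyl (2E,4E)-5-iodopenta-2,4-dienoate
Product: 27 (2E,4E)-5-iodopenta-2,4-dienoic acid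
Conditions: LiOH, THF/H2O, 0 °C; then 1 M HCl to pH 2
Reagents that add atoms: lithium hydroxide, [Li+].[OH-]
Why: Saponification of the ethyl ester at low temperature leaves the dienyl iodide intact.

Step 20
Reactants: 28 cyclopentane-1,3-dione
Product: 29 2-nitrocyclopentane-1,3-dione (enol form, 3-hydroxy-2-nitrocyclopent-2-enone)
Conditions: fuming HNO3, AcOH, 10 °C
Reagents that add atoms: nitric acid, O[N+](=O)[O-]
Why: Electrophilic nitration takes place at the doubly activated C2 of the enolised cyclic 1,3-diketone.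

Step 21
Reactants: 29 2-nitrocyclopentane-1,3-dione
Product: 30 2-amino-3-hydroxycyclopent-2-en-1-one hydrochloride
Conditions: H2 (1 atm), Pd on carbon, HCl, MeOH, rt
Reagents that add atoms: hydrogen chloride, Cl
Why: Catalytic hydrogenation reduces the nitro group to the amine, which is trapped as its hydrochloride so that the α-amino diketone cannot self-condense.

Step 22
Reactants: 27 (2E,4E)-5-iodopenta-2,4-dienoic acid; 30 2-amino-3-hydroxycyclopent-2-en-1-one hydrochloride
Product: 32 (2E,4E)-N-(2-hydroxy-5-oxocyclopent-1-en-1-yl)-5-iodopenta-2,4-dienamide, via benzotriazolyl ester 31 (not isolated)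
Conditions: EDC·HCl, HOBt, DMF, 0 °C; then 30, i-Pr2NEt, 0 °C to rt, dark
Reagents that add atoms: 1-hydroxybenzotriazole, On1nnc2ccccc12 (its atoms are carried only by 31)
Why: Carbodiimide amide coupling proceeds through the active ester 31, and any acyl group that lands on the enol oxygen of 30 is an activated ester next to the amine and should migrate to nitrogen.

**Second coupling and release**

Step 23
Reactants: 24 (2E,4E,6R)-N-[(3aR,7aS)-7a-ethenyl-2,2-dimethyl-5-oxo-3a,4,5,7a-tetrahydro-1,3-benzodioxol-6-yl]-4,6-dimethyldeca-2,4-dienamide; 32 (2E,4E)-N-(2-hydroxy-5-oxocyclopent-1-en-1-yl)-5-iodopenta-2,4-dienamide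
Product: 33 (2E,4E,6R)-N-[(3aR,7aS)-7a-{(1E,3E,5E)-7-[(2-hydroxy-5-oxocyclopent-1-en-1-yl)amino]-7-oxohepta-1,3,5-trien-1-yl}-2,2-dimethyl-5-oxo-3a,4,5,7a-tetrahydro-1,3-benzodioxol-6-yl]-4,6-dimethyldeca-2,4-dienamide (4,5-O-isopropylidene derivative of the target)
Conditions: Pd(OAc)2 (10 mol%), Bu4NCl, NaHCO3, DMF, rt to 40 °C, dark; work-up at pH 4–5
Reagents that add atoms: none
Why: In this ligand-free Heck reaction the dienyl iodide adds oxidatively to zerovalent palladium formed from Pd(OAc)2, the monosubstituted C4 vinyl group inserts with the new C–C bond at its terminal carbon, and β-hydride elimination can only occur away from the quaternary C4 and so gives the E alkene, while the trisubstituted enamide and dienamide alkenes are too hindered to insert.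

Step 24
Reactants: 33 4,5-O-isopropylidene derivative of the target
Product: 34 (2E,4E,6R)-N-[(3S,4R)-3,4-dihydroxy-3-{(1E,3E,5E)-7-[(2-hydroxy-5-oxocyclopent-1-en-1-yl)amino]-7-oxohepta-1,3,5-trien-1-yl}-6-oxocyclohex-1-en-1-yl]-4,6-dimethyldeca-2,4-dienamide (CNP0284264.2)
Conditions: AcOH/H2O (4:1), 40 °C
Reagents that add atoms: none
Why: Mild acid hydrolysis removes the acetonide, and the tertiary C4–O bond should not ionise because both alkenes flanking it are electron-poor (enone and trienamide).

**Compound list**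

1 | D-malic acid, (R)-2-hydroxybutanedioic acid | OC(=O)C[C@@H](O)C(=O)O | starting material
2 | (R)-2-(2,2-dimethyl-5-oxo-1,3-dioxolan-4-yl)acetic acid | OC(=O)C[C@H]1OC(C)(C)OC1=O | intermediate
3 | (R)-5-(2-hydroxyethyl)-2,2-dimethyl-1,3-dioxolan-4-one | OCC[C@H]1OC(C)(C)OC1=O | intermediate
4 | (R)-5-[2-(tert-butyldiphenylsilyloxy)ethyl]-2,2-dimethyl-1,3-dioxolan-4-one | CC(C)(C)[Si](OCC[C@H]1OC(C)(C)OC1=O)(c1ccccc1)c1ccccc1 | intermediate
5 | vinylmagnesium bromide | C=C[Mg]Br | starting material
6 | (R)-6-(tert-butyldiphenylsilyloxy)-4-hydroxyhex-1-en-3-one, present as its bromomagnesium alkoxide | C=CC(=O)[C@H](O)CCO[Si](c1ccccc1)(c1ccccc1)C(C)(C)C | intermediate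
7 | (R)-6-(tert-butyldiphenylsilyloxy)-3-vinylhex-1-ene-3,4-diol | C=CC(O)(C=C)[C@H](O)CCO[Si](c1ccccc1)(c1ccccc1)C(C)(C)C | intermediate
8 | tert-butyl{2-[(R)-2,2-dimethyl-5,5-divinyl-1,3-dioxolan-4-yl]ethoxy}diphenylsilane | C=CC1(C=C)OC(C)(C)O[C@@H]1CCO[Si](c2ccccc2)(c2ccccc2)C(C)(C)C | intermediate
9 | 2-[(R)-2,2-dimethyl-5,5-divinyl-1,3-dioxolan-4-yl]ethanol | C=CC1(C=C)OC(C)(C)O[C@@H]1CCO | intermediate
10 | 2-[(R)-2,2-dimethyl-5,5-divinyl-1,3-dioxolan-4-yl]acetaldehyde | C=CC1(C=C)OC(C)(C)O[C@@H]1CC=O | intermediate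
11 | 1-[(R)-2,2-dimethyl-5,5-divinyl-1,3-dioxolan-4-yl]but-3-en-2-ol, carbinol epimers | C=CC(O)C[C@H]1OC(C)(C)OC1(C=C)C=C | intermediate
12 | (R)-1-(2,2-dimethyl-5,5-divinyl-1,3-dioxolan-4-yl)but-3-en-2-one | C=CC(=O)C[C@H]1OC(C)(C)OC1(C=C)C=C | intermediate
13 | (3aR,7aS)-7a-ethenyl-2,2-dimethyl-3a,4-dihydro-1,3-benzodioxol-5(7aH)-one | O=C1C=C[C@@](OC(C)(C)O2)(C=C)[C@H]2C1 | intermediate
14 | (3aR,7aS)-7a-ethenyl-6-iodo-2,2-dimethyl-3a,4-dihydro-1,3-benzodioxol-5(7aH)-one | O=C1C(I)=C[C@@](OC(C)(C)O2)(C=C)[C@H]2C1 | intermediate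
15 | (R)-4-benzyloxazolidin-2-one | O=C1N[C@H](Cc2ccccc2)CO1 | starting material
16 | hexanoyl chloride | CCCCCC(=O)Cl | starting material
17 | (R)-4-benzyl-3-hexanoyloxazolidin-2-one | CCCCCC(=O)N1[C@H](Cc2ccccc2)COC1=O | intermediate
18 | sodium (Z)-enolate of 17 | CCCC/C=C(\[O-])N1[C@H](Cc2ccccc2)COC1=O.[Na+] | intermediate
19 | (R)-4-benzyl-3-[(R)-2-methylhexanoyl]oxazolidin-2-one | CCCC[C@@H](C)C(=O)N1[C@H](Cc2ccccc2)COC1=O | intermediate
20 | (R)-2-methylhexan-1-ol | CCCC[C@@H](C)CO | intermediate
21 | (R)-2-methylhexanal | CCCC[C@@H](C)C=O | intermediate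
22 | (2E,4R)-2,4-dimethyloct-2-enal | CCCC[C@@H](C)/C=C(\C)C=O | intermediate
23 | (2E,4E,6R)-4,6-dimethyldeca-2,4-dienamide | CCCC[C@@H](C)/C=C(C)/C=C/C(N)=O | intermediate
24 | (2E,4E,6R)-N-[(3aR,7aS)-7a-ethenyl-2,2-dimethyl-5-oxo-3a,4,5,7a-tetrahydro-1,3-benzodioxol-6-yl]-4,6-dimethyldeca-2,4-dienamide | CCCC[C@@H](C)/C=C(C)/C=C/C(=O)NC1=C[C@@](OC(C)(C)O2)(C=C)[C@H]2CC1=O | intermediate
25 | ethyl (E)-4-oxobut-2-enoate | CCOC(=O)/C=C/C=O | starting material
26 | ethyl (2E,4E)-5-iodopenta-2,4-dienoate | CCOC(=O)/C=C/C=C/I | intermediate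
27 | (2E,4E)-5-iodopenta-2,4-dienoic acid | OC(=O)/C=C/C=C/I | intermediate
28 | cyclopentane-1,3-dione | O=C1CCC(=O)C1 | starting material
29 | 2-nitrocyclopentane-1,3-dione, enol form | O=C1CCC(O)=C1[N+](=O)[O-] | intermediate
30 | 2-amino-3-hydroxycyclopent-2-en-1-one hydrochloride | NC1=C(O)CCC1=O.Cl | intermediate
31 | 1H-benzotriazol-1-yl (2E,4E)-5-iodopenta-2,4-dienoate | O=C(/C=C/C=C/I)On1nnc2ccccc12 | intermediate
32 | (2E,4E)-N-(2-hydroxy-5-oxocyclopent-1-en-1-yl)-5-iodopenta-2,4-dienamide | O=C(/C=C/C=C/I)NC1=C(O)CCC1=O | intermediate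
33 | 4,5-O-isopropylidene derivative of the target (full name in step 23) | CCCC[C@@H](C)/C=C(C)/C=C/C(=O)NC1=C[C@@](OC(C)(C)O2)(/C=C/C=C/C=C/C(=O)NC3=C(O)CCC3=O)[C@H]2CC1=O | intermediate
34 | CNP0284264.2 (full name in step 24) | CCCC[C@@H](C)/C=C(C)/C=C/C(=O)NC1=C[C@@](O)(/C=C/C=C/C=C/C(=O)NC2=C(O)CCC2=O)[C@H](O)CC1=O | target

**Count and risks**

Total step count: 24. Longest linear sequence: 14 steps (steps 1–11, 17, 23 and 24, from D-malic acid).

Most likely to fail:

1. Step 17. The carbonate base may deprotonate C6 and expel the C5 oxygen (E1cB opening of the dioxolane) in the iodoenone or in the product, and C–N bond formation with a conjugated primary amide may be slow. Fallback, from 14 and back at 24: the ketone is taken out of play first. Luche reduction of 14 (NaBH4, CeCl3·7H2O, MeOH, −78 °C) should give the iodo allylic alcohol (3aR,7aS)-7a-ethenyl-6-iodo-2,2-dimethyl-3a,4,5,7a-tetrahydro-1,3-benzodioxol-5-ol F1. This plain vinyl iodide is coupled with 23 (CuI, N,N′-dimethylethane-1,2-diamine, Cs2CO3, THF, 60 °C) to the hydroxy enamide (2E,4E,6R)-N-[(3aR,7aS)-7a-ethenyl-5-hydroxy-2,2-dimethyl-3a,4,5,7a-tetrahydro-1,3-benzodioxol-6-yl]-4,6-dimethyldeca-2,4-dienamide F2. Dess–Martin oxidation of F2 then returns 24.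

2. Step 23. Insertion into a vinyl group on a quaternary carbon may be slow, so that the dienyl iodide decomposes or homocouples first, and palladium hydride may isomerise the polyene. Fallback, from 24 and back at 33: the vinyl group is turned into the nucleophilic partner. Cross-metathesis of 24 with vinylboronic acid pinacol ester (second-generation Hoveyda–Grubbs catalyst, CH2Cl2, 40 °C) should give the E alkenylboronate (2E,4E,6R)-N-{(3aR,7aS)-2,2-dimethyl-5-oxo-7a-[(E)-2-(4,4,5,5-tetramethyl-1,3,2-dioxaborolan-2-yl)ethenyl]-3a,4,5,7a-tetrahydro-1,3-benzodioxol-6-yl}-4,6-dimethyldeca-2,4-dienamide F3. Suzuki–Miyaura coupling of F3 with 32 (Pd(dppf)Cl2, K3PO4, THF/H2O, rt) gives 33.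

3. Step 10. Initiation at the hindered C4 vinyl groups or at the electron-poor enone may be slow, so that catalyst decay or enone oligomerisation outruns ring closure. Fallback, from 11 and back at 13: the ring is closed one oxidation level lower, where the allylic alcohol alkene is a better metathesis partner and the acetonide still enforces cis fusion. The same catalyst in CH2Cl2 at 40 °C should convert 11 into the cyclohexenol (3aR,7aS)-7a-ethenyl-2,2-dimethyl-3a,4,5,7a-tetrahydro-1,3-benzodioxol-5-ol F4. Oxidation of F4 with MnO2 in CH2Cl2 gives 13.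

**Further compounds**

F1 | step 17 | (3aR,7aS)-7a-ethenyl-6-iodo-2,2-dimethyl-3a,4,5,7a-tetrahydro-1,3-benzodioxol-5-ol, C5 epimers | OC1C(I)=C[C@@](OC(C)(C)O2)(C=C)[C@H]2C1
F2 | step 17 | (2E,4E,6R)-N-[(3aR,7aS)-7a-ethenyl-5-hydroxy-2,2-dimethyl-3a,4,5,7a-tetrahydro-1,3-benzodioxol-6-yl]-4,6-dimethyldeca-2,4-dienamide, C5 epimers | CCCC[C@@H](C)/C=C(C)/C=C/C(=O)NC1=C[C@@](OC(C)(C)O2)(C=C)[C@H]2CC1O
F3 | step 23 | (2E,4E,6R)-N-{(3aR,7aS)-2,2-dimethyl-5-oxo-7a-[(E)-2-(4,4,5,5-tetramethyl-1,3,2-dioxaborolan-2-yl)ethenyl]-3a,4,5,7a-tetrahydro-1,3-benzodioxol-6-yl}-4,6-dimethyldeca-2,4-dienamide | CCCC[C@@H](C)/C=C(C)/C=C/C(=O)NC1=C[C@@](OC(C)(C)O2)(/C=C/B3OC(C)(C)C(C)(C)O3)[C@H]2CC1=O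
F4 | step 10 | (3aR,7aS)-7a-ethenyl-2,2-dimethyl-3a,4,5,7a-tetrahydro-1,3-benzodioxol-5-ol, C5 epimers | OC1C=C[C@@](OC(C)(C)O2)(C=C)[C@H]2C1
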